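**Plan**

- The ring is numbered from the formyl carbon: C1 (CHO), C2 (side chain), C3 (OH), C4 (OMe), C5 (H), C6 (OH). The oxygens on C3 and C6 are para, so the ring is a reduced 2-methoxy-1,4-benzoquinone. A 4-methoxyphenol from a chromium carbene benzannulation maps directly onto it.
- Retrosynthesis: hydroquinone aldehyde, back to the formylquinone, back to the 4-methoxyphenol acetal. The ring bonds C3–C2, C1–C6 and C6–C5 are then cut to give a methoxy(1-methoxyvinyl)carbene complex of zerovalent chromium (C3, C4, C5, plus one CO for C6) and an internal alkyne (C1, C2).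
- The alkyne is cut at the propargylic C–C bond into an acetylide (3,3-diethoxyprop-1-yne) and a terminal epoxide.
- Forward: the chain is joined first (epoxide opening, acetylation), the single ring is closed in step 6, and an oxidation/reduction pair then frees the C3 hydroxyl and the aldehyde.
- Stereochemistry: the one stereocenter (R, the acetate carbinol) comes from hydrolytic kinetic resolution of racemic 2-undecyloxirane and is carried through unchanged.

Key step: step 6

Assumption: in the acidic aqueous medium of the cerium oxidation (step 7) the diethyl acetal is taken to hydrolyse in the same flask, after the ring has been oxidized.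

**Step 1**
Reactants: 1 tridec-1-ene
Product: 2 rac-2-undecyloxirane
Conditions: mCPBA, CH2Cl2, 0 °C to rt
Reagents that add atoms: 3-chloroperoxybenzoic acid (mCPBA), O=C(OO)c1cccc(Cl)c1
Why: Prilezhaev epoxidation of an unhindered terminal alkene by a peracid is concerted and needs no selectivity, because the racemate is resolved in the next step.

**Step 2**
Reactants: 2 rac-2-undecyloxirane
Product: 3 (R)-2-undecyloxirane
Conditions: (R,R)-(salen)Co(OAc) (0.5 mol %; salen = N,N'-bis(3,5-di-tert-butylsalicylidene)cyclohexane-1,2-diaminate), H2O (0.55 equiv), THF, 0 °C to rt; distillation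
Reagents that add atoms: none
Why: Hydrolytic kinetic resolution: the chiral salen acetate complex of trivalent cobalt activates epoxide and water and should hydrolyse the (S)-epoxide much faster, so the unreacted (R)-epoxide, separable from the diol by distillation, supplies the only stereocenter of the target.

**Step 3**
Reactants: 4 3,3-diethoxyprop-1-yne; 3 (R)-2-undecyloxirane
Product: 6 (R)-1,1-diethoxyhexadec-2-yn-5-ol, via lithium 3,3-diethoxyprop-1-ynide 5 (not isolated)
Conditions: 4, n-BuLi, THF, −78 °C; BF3·OEt2; then 3, −78 °C; aq NH4Cl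
Reagents that add atoms: none
Why: Yamaguchi–Hirao alkynylation: the lithium acetylide opens the BF3-activated epoxide by SN2 attack at the unsubstituted carbon, so the stereocenter is not involved and stays (R), and the acetal should tolerate BF3·OEt2 at −78 °C.

**Step 4**
Reactants: 6 (R)-1,1-diethoxyhexadec-2-yn-5-ol
Product: 7 (R)-1,1-diethoxyhexadec-2-yn-5-yl acetate
Conditions: Ac2O, pyridine, DMAP (cat.), CH2Cl2, 0 °C to rt
Reagents that add atoms: acetic anhydride, CC(=O)OC(C)=O
Why: DMAP-catalysed acylation of a secondary alcohol in basic medium leaves the acetal and the alkyne alone and does not touch the stereocenter.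

**Step 5**
Reactants: 8 methyl vinyl ether; 9 chromium hexacarbonyl, Cr(CO)6
Product: 12 pentacarbonyl[methoxy(1-methoxyvinyl)carbene]chromium, via 1-methoxyvinyllithium 10 (not isolated), via lithium pentacarbonyl(2-methoxyprop-2-enoyl)chromate 11 (not isolated)
Conditions: 8, t-BuLi, THF, −78 to 0 °C; Cr(CO)6, Et2O, −78 °C to rt; evaporate; Me3OBF4, CH2Cl2, 0 °C
Reagents that add atoms: trimethyloxonium tetrafluoroborate, C[O+](C)C.F[B-](F)(F)F
Why: Fischer carbene synthesis: the α-lithiated enol ether adds to a carbonyl ligand of Cr(CO)6 and the resulting acylchromate is O-methylated by the oxonium salt, as in the preparation of the known 3,4-dihydro-2H-pyran-6-yl(methoxy)carbene complex, of which 12 is the open-chain analogue.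

**Step 6**
Reactants: 12 pentacarbonyl[methoxy(1-methoxyvinyl)carbene]chromium (1.3 equiv); 7 (R)-1,1-diethoxyhexadec-2-yn-5-yl acetate
Product: 14 (R)-1-[2-(diethoxymethyl)-3-hydroxy-5,6-dimethoxyphenyl]tridecan-2-yl acetate, via tricarbonylchromium arene complex 13 (not isolated)
Conditions: THF (0.05 M), 50 °C, argon; then air, rt; Et3N-deactivated SiO2
Reagents that add atoms: none
Why: Dötz benzannulation: loss of one CO from 12 lets alkyne 7 bind and insert into the Cr=C bond to give a vinylcarbene, a CO ligand then inserts to give a chromium-bound dienylketene, and six-electron electrocyclization followed by enolization gives the 4-methoxyphenol on Cr(CO)3, which air sets free. The closest known reaction is the benzannulation of 2-alkoxyalkenyl(methoxy)carbene complexes of zerovalent chromium, such as the dihydropyranyl complex, with internal alkynes. The benzene ring closes by forming C3–C2 (carbene carbon to alkyne), C1–C6 (alkyne to the inserted CO) and, in the electrocyclic closure, C6–C5 (CO carbon to the vinyl CH2), a formal [3+2+1] assembly. No stereocenter is formed, and the acetate stereocenter, two atoms away from the alkyne, is not touched under the neutral conditions. The step needs regioselective alkyne insertion: the larger alkyne substituent is placed next to the CO-derived carbon, and the α-branched diethoxymethyl group is larger than the chain CH2, so the acetal should end up on C1 and the chain on C2, with any regioisomer removed by chromatography. Because the phenol oxygen on C6 arises para to the carbene methoxy on C3, the three ring oxygens are differentiated for the oxidation that follows.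

**Step 7**
Reactants: 14 (R)-1-[2-(diethoxymethyl)-3-hydroxy-5,6-dimethoxyphenyl]tridecan-2-yl acetate
Product: 16 (R)-1-(2-formyl-5-methoxy-3,6-dioxocyclohexa-1,4-dien-1-yl)tridecan-2-yl acetate, via diethyl acetal quinone 15 (not isolated)
Conditions: (NH4)2Ce(NO3)6 (2.5 equiv), MeCN/H2O, 0 °C to rt; extracted and used crude
Reagents that add atoms: water, O
Why: Oxidative demethylation of a 4-methoxyphenol: tetravalent cerium removes two electrons, water adds at C3 and methanol is lost to give the p-quinone while the C4 methoxy (now a vinylogous ester) stays, and the acid formed in the flask hydrolyses the acetal to the aldehyde.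

**Step 8**
Reactants: 16 (R)-1-(2-formyl-5-methoxy-3,6-dioxocyclohexa-1,4-dien-1-yl)tridecan-2-yl acetate
Product: 17 (R)-1-(2-formyl-3,6-dihydroxy-5-methoxyphenyl)tridecan-2-yl acetate (the target)
Conditions: Na2S2O4, EtOAc/H2O, rt, argon
Reagents that add atoms: none
Why: Dithionite reduction of a p-quinone to the hydroquinone is fast in a two-phase system at room temperature and should leave the hindered aryl aldehyde, the acetate and the stereocenter alone.

**Compound list**

1 | tridec-1-ene | C=CCCCCCCCCCCC | starting material
2 | rac-2-undecyloxirane | CCCCCCCCCCCC1CO1 | intermediate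
3 | (R)-2-undecyloxirane | CCCCCCCCCCC[C@@H]1CO1 | intermediate
4 | 3,3-diethoxyprop-1-yne | C#CC(OCC)OCC | starting material
5 | lithium 3,3-diethoxyprop-1-ynide (formed in the flask, not isolated) | [Li]C#CC(OCC)OCC | intermediate
6 | (R)-1,1-diethoxyhexadec-2-yn-5-ol | CCCCCCCCCCC[C@H](CC#CC(OCC)OCC)O | intermediate
7 | (R)-1,1-diethoxyhexadec-2-yn-5-yl acetate | CCCCCCCCCCC[C@H](CC#CC(OCC)OCC)OC(C)=O | intermediate
8 | methyl vinyl ether | COC=C | starting material
9 | chromium hexacarbonyl, Cr(CO)6 | O=C=[Cr](=C=O)(=C=O)(=C=O)(=C=O)=C=O | starting material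
10 | 1-methoxyvinyllithium (formed in the flask, not isolated) | [Li]C(=C)OC | intermediate
11 | lithium pentacarbonyl(2-methoxyprop-2-enoyl)chromate (formed in the flask, not isolated) | [Li+].[O-]C(C(=C)OC)=[Cr](=C=O)(=C=O)(=C=O)(=C=O)=C=O | intermediate
12 | pentacarbonyl[methoxy(1-methoxyvinyl)carbene]chromium | COC(C(=C)OC)=[Cr](=C=O)(=C=O)(=C=O)(=C=O)=C=O | intermediate
13 | tricarbonyl(η6-arene)chromium complex of phenol 14 (not isolated; the arene–chromium bonding is written as two fragments) | CCCCCCCCCCC[C@H](Cc1c(OC)c(OC)cc(O)c1C(OCC)OCC)OC(C)=O.O=C=[Cr](=C=O)=C=O | intermediate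
14 | (R)-1-[2-(diethoxymethyl)-3-hydroxy-5,6-dimethoxyphenyl]tridecan-2-yl acetate | CCCCCCCCCCC[C@H](Cc1c(OC)c(OC)cc(O)c1C(OCC)OCC)OC(C)=O | intermediate
15 | (R)-1-[2-(diethoxymethyl)-5-methoxy-3,6-dioxocyclohexa-1,4-dien-1-yl]tridecan-2-yl acetate (not isolated) | CCCCCCCCCCC[C@H](CC1=C(C(OCC)OCC)C(=O)C=C(OC)C1=O)OC(C)=O | intermediate
16 | (R)-1-(2-formyl-5-methoxy-3,6-dioxocyclohexa-1,4-dien-1-yl)tridecan-2-yl acetate | CCCCCCCCCCC[C@H](CC1=C(C=O)C(=O)C=C(OC)C1=O)OC(C)=O | intermediate
17 | (R)-1-(2-formyl-3,6-dihydroxy-5-methoxyphenyl)tridecan-2-yl acetate | CCCCCCCCCCC[C@H](Cc1c(O)c(OC)cc(O)c1C=O)OC(C)=O | target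

**Step count and risks**

Total step count: 8. Longest linear sequence: 7 steps (steps 1, 2, 3, 4, 6, 7, 8, from tridec-1-ene); step 5 supplies the carbene complex in a one-step branch.

Steps most likely to fail:

1. Step 6. The alkyne may insert with poor regiocontrol, because the steric difference between the diethoxymethyl group and the chain CH2 is modest and the inductive pull of the acetal may oppose it. The internal alkyne may also react sluggishly with the donor-substituted complex. The fallback sets out from 12 and 4, draws on epoxide 3, and comes back at 14. Complex 12 would be heated in THF with the terminal alkyne 4, whose terminal hydrogen fixes the insertion regiochemistry, to give 2-(diethoxymethyl)-4,5-dimethoxyphenol F1. Silylation with i-Pr3SiCl and imidazole would give [2-(diethoxymethyl)-4,5-dimethoxyphenoxy]tri(propan-2-yl)silane F2. The bulky silyl ether shields C5, so n-BuLi should remove the proton on C2, which lies between the acetal and the C3 methoxy (directed ortho-metalation), giving {2-(diethoxymethyl)-5,6-dimethoxy-3-[tri(propan-2-yl)silyloxy]phenyl}lithium F3. Opening of epoxide 3 at its CH2 in the presence of BF3·OEt2 at −78 °C would give (R)-1-{2-(diethoxymethyl)-5,6-dimethoxy-3-[tri(propan-2-yl)silyloxy]phenyl}tridecan-2-ol F4. Acetylation (Ac2O, pyridine, DMAP) would give (R)-1-{2-(diethoxymethyl)-5,6-dimethoxy-3-[tri(propan-2-yl)silyloxy]phenyl}tridecan-2-yl acetate F5, and Bu4NF buffered with acetic acid would remove the silyl group to give 14.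

2. Step 7. The formylquinone is a strong electrophile and may add water or decompose in the acidic oxidizing medium, and uneven acetal hydrolysis may leave a mixture. The fallback sets out from 14 and comes back at 17. Oxidation with PhI(OAc)2 in MeCN/H2O over NaHCO3 at 0 °C should give the quinone 15 with the acetal intact, now isolated. Na2S2O4 would reduce it to (R)-1-[2-(diethoxymethyl)-3,6-dihydroxy-5-methoxyphenyl]tridecan-2-yl acetate F6, and pyridinium p-toluenesulfonate in acetone/water would then unmask the aldehyde on the electron-rich ring to give 17. No formylquinone is handled in this sequence.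

3. Step 5. α-Lithiation of the volatile enol ether may be incomplete, so left-over t-BuLi attacks Cr(CO)6, and the vinyllithium may decompose on warming. The fallback sets out from 9 and comes back at 12 without an organolithium reagent. Commercial methyl 2-methoxyprop-2-enoate would be saponified with LiOH to 2-methoxyprop-2-enoic acid F7 and converted with oxalyl chloride into 2-methoxyprop-2-enoyl chloride F8. Cr(CO)6 would be reduced with sodium naphthalenide (NaC10H8) in THF at −78 °C to disodium pentacarbonylchromate, Na2Cr(CO)5 F9. Acylation of F9 with F8 would give sodium pentacarbonyl(2-methoxyprop-2-enoyl)chromate F10, and Me3OBF4 would methylate it on oxygen to give 12.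

**Further compounds**

F1 | step 6 | 2-(diethoxymethyl)-4,5-dimethoxyphenol | CCOC(OCC)c1cc(OC)c(OC)cc1O
F2 | step 6 | [2-(diethoxymethyl)-4,5-dimethoxyphenoxy]tri(propan-2-yl)silane | CCOC(OCC)c1cc(OC)c(OC)cc1O[Si](C(C)C)(C(C)C)C(C)C
F3 | step 6 | {2-(diethoxymethyl)-5,6-dimethoxy-3-[tri(propan-2-yl)silyloxy]phenyl}lithium | CCOC(OCC)c1c([Li])c(OC)c(OC)cc1O[Si](C(C)C)(C(C)C)C(C)C
F4 | step 6 | (R)-1-{2-(diethoxymethyl)-5,6-dimethoxy-3-[tri(propan-2-yl)silyloxy]phenyl}tridecan-2-ol | CCCCCCCCCCC[C@H](Cc1c(OC)c(OC)cc(O[Si](C(C)C)(C(C)C)C(C)C)c1C(OCC)OCC)O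
F5 | step 6 | (R)-1-{2-(diethoxymethyl)-5,6-dimethoxy-3-[tri(propan-2-yl)silyloxy]phenyl}tridecan-2-yl acetate | CCCCCCCCCCC[C@H](Cc1c(OC)c(OC)cc(O[Si](C(C)C)(C(C)C)C(C)C)c1C(OCC)OCC)OC(C)=O
F6 | step 7 | (R)-1-[2-(diethoxymethyl)-3,6-dihydroxy-5-methoxyphenyl]tridecan-2-yl acetate | CCCCCCCCCCC[C@H](Cc1c(O)c(OC)cc(O)c1C(OCC)OCC)OC(C)=O
F7 | step 5 | 2-methoxyprop-2-enoic acid | C=C(OC)C(=O)O
F8 | step 5 | 2-methoxyprop-2-enoyl chloride | C=C(OC)C(=O)Cl
F9 | step 5 | disodium pentacarbonylchromate, Na2Cr(CO)5 | [Na+].[Na+].O=C=[Cr-2](=C=O)(=C=O)(=C=O)=C=O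
F10 | step 5 | sodium pentacarbonyl(2-methoxyprop-2-enoyl)chromate | [Na+].[O-]C(C(=C)OC)=[Cr](=C=O)(=C=O)(=C=O)(=C=O)=C=O
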